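**Plan**

- Retrosynthetic cuts, in order: C3–C4 of the pyranone ring C (formyl C–H added across an enol ether); the O1–C2 vinyl ether bond; the C4–C4a formyl bond; the C8–CH2 bond to the lavandulyl chain; the Cα–prenyl bond of the chain.
- Enabling feature: C4 sits on ring A ortho to O1, and C2 carries both O1 and ring B. C2–C3 can therefore be carried as an aryl 1-arylvinyl ether whose terminal CH2 (C3) is 1,6 to the formyl carbon, so an intramolecular hydroacylation closes ring C and creates C2 in one event.
- Forward: rings A and B are bought. The chain is built (Evans deconjugative alkylation) and joined to C8 by sp3–sp2 Negishi coupling on a symmetric bis-MOM arene; C4 is then added by ortho-lithiation/formylation, O1 is vinylated, and ring C is closed last.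
- Stereochemistry: the side-chain centre comes from the (S)-4-benzyloxazolidinone auxiliary; C2 (S) comes from the chiral Rh–bisphosphine catalyst of the ring closure.

Key step: step 13

Remark: Lav = (2R)-5-methyl-2-(prop-1-en-2-yl)hex-4-en-1-yl, the side chain of the target. The same spatial arrangement is (S) in lavandulol and its iodide because the CIP priorities change.
Remark: the sense of induction of the Rh catalyst at C2 cannot be predicted with certainty; a first run would show which enantiomer of the ligand gives the 2S epimer.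
Remark: reagents over the arrow are not numbered; organometallic and enolate species generated in the flask are.

**Route**

Step 1
Reactants: 1 (S)-4-benzyloxazolidin-2-one; 2 3-methylbut-2-enoyl chloride
Product: 4 (S)-4-benzyl-3-(3-methylbut-2-enoyl)oxazolidin-2-one, via lithium oxazolidinide 3 (not isolated)
Conditions: n-BuLi, THF, −78 °C; then 2, −78 → 0 °C
Reagents that add atoms: none
Why: N-acylation of the lithiated oxazolidinone by the acid chloride (Evans imide formation) should proceed cleanly and touches no stereocentre.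

Step 2
Reactants: 4 (S)-4-benzyl-3-(3-methylbut-2-enoyl)oxazolidin-2-one; 5 prenyl bromide (1-bromo-3-methylbut-2-ene)
Product: 7 (S)-4-benzyl-3-[(2S)-5-methyl-2-(prop-1-en-2-yl)hex-4-enoyl]oxazolidin-2-one, via sodium dienolate 6 (not isolated)
Conditions: NaHMDS, THF, −78 °C; then 5, −78 → −30 °C
Reagents that add atoms: none
Why: Evans deconjugative α-alkylation: γ-deprotonation gives the chelated Z(O)-dienolate, which should be alkylated at Cα on the face opposite the C4 benzyl group, setting the side-chain stereocentre and moving the double bond into the isopropenyl position.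

Step 3
Reactants: 7 (S)-4-benzyl-3-[(2S)-5-methyl-2-(prop-1-en-2-yl)hex-4-enoyl]oxazolidin-2-one
Product: 8 (S)-lavandulol [(2S)-5-methyl-2-(prop-1-en-2-yl)hex-4-en-1-ol]
Conditions: LiBH4, MeOH (1 equiv), Et2O, 0 °C
Reagents that add atoms: none
Why: Reductive cleavage of the N-acyloxazolidinone with lithium borohydride should give the primary alcohol without epimerisation or alkene migration and return the auxiliary.

Step 4
Reactants: 8 (S)-lavandulol
Product: 9 (S)-lavandulyl iodide [(3S)-3-(iodomethyl)-2,6-dimethylhepta-1,5-diene]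
Conditions: I2, PPh3, imidazole, CH2Cl2, 0 °C → rt
Reagents that add atoms: iodine, II
Why: Appel-type iodination is an SN2 displacement at the primary carbon and should leave the adjacent stereocentre and both alkenes untouched.

Step 5
Reactants: 10 5-methoxyresorcinol (5-methoxybenzene-1,3-diol)
Product: 11 1-methoxy-3,5-bis(methoxymethoxy)benzene
Conditions: MOMCl, i-Pr2NEt, CH2Cl2, 0 °C → rt
Reagents that add atoms: chloromethyl methyl ether (MOMCl), COCCl
Why: Standard O-alkylation of both phenols gives the bis-MOM ether, which serves as protecting group and as ortho-directing group.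

Step 6
Reactants: 11 1-methoxy-3,5-bis(methoxymethoxy)benzene
Product: 13 2-iodo-5-methoxy-1,3-bis(methoxymethoxy)benzene, via 2-lithio arene 12 (not isolated)
Conditions: n-BuLi, THF, 0 °C; then I2, −78 °C → rt
Reagents that add atoms: iodine, II
Why: Directed ortho-metalation should occur at C2, the position flanked by the two strongly coordinating OMOM groups, and iodine quench fixes the future C8 attachment point.

Step 7
Reactants: 9 (S)-lavandulyl iodide; 13 2-iodo-5-methoxy-1,3-bis(methoxymethoxy)benzene
Product: 16 2-Lav-5-methoxy-1,3-bis(methoxymethoxy)benzene, via lavandulyllithium 14 (not isolated), via lavandulylzinc chloride 15 (not isolated)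
Conditions: 9, t-BuLi (2.1 equiv), Et2O, −78 °C; ZnCl2, THF, −78 °C → rt; then 13, Pd(OAc)2 (4 mol%), SPhos (8 mol%), THF, 50 °C
Reagents that add atoms: none
Why: Polar iodine–lithium exchange, transmetalation to zinc and Negishi sp3–sp2 coupling with a bulky biarylphosphine should join the chain to the di-ortho-alkoxy aryl iodide with the β-stereocentre intact.

Step 8
Reactants: 16 2-Lav-5-methoxy-1,3-bis(methoxymethoxy)benzene
Product: 18 3-Lav-6-methoxy-2,4-bis(methoxymethoxy)benzaldehyde, via aryllithium 17 (not isolated)
Conditions: n-BuLi, TMEDA, THF, −20 → 0 °C; then DMF, −78 °C → rt; aq NH4Cl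
Reagents that add atoms: N,N-dimethylformamide (DMF), CN(C)C=O
Why: Directed ortho-metalation/formylation: the two remaining ring C–H positions are equivalent by symmetry, each between OMOM and OMe, so a single aldehyde should form and the symmetry is broken.

Step 9
Reactants: 18 3-Lav-6-methoxy-2,4-bis(methoxymethoxy)benzaldehyde
Product: 19 2-hydroxy-3-Lav-6-methoxy-4-(methoxymethoxy)benzaldehyde
Conditions: MgBr2·OEt2 (2 equiv), Et2O/CH2Cl2, 0 °C → rt
Reagents that add atoms: none
Why: Chelation-controlled acetal cleavage: magnesium bound between the formyl oxygen and the ortho acetal oxygen should activate only the MOM group next to the aldehyde, leaving the 4-OMOM and the methyl ether.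

Step 10
Reactants: 20 2'-hydroxyacetophenone
Product: 21 1-[2-(methoxymethoxy)phenyl]ethan-1-one
Conditions: MOMCl, i-Pr2NEt, CH2Cl2, 0 → 40 °C
Reagents that add atoms: chloromethyl methyl ether (MOMCl), COCCl
Why: O-alkylation of the phenol installs the same protecting group as on ring A so that both are removed together at the end.

Step 11
Reactants: 21 1-[2-(methoxymethoxy)phenyl]ethan-1-one
Product: 23 1-[2-(methoxymethoxy)phenyl]ethenyl trifluoromethanesulfonate, via potassium enolate 22 (not isolated)
Conditions: KHMDS, THF, −78 °C; then PhNTf2, −78 → 0 °C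
Reagents that add atoms: N-phenylbis(trifluoromethanesulfonimide) (PhNTf2), O=S(=O)(N(c1ccccc1)S(=O)(=O)C(F)(F)F)C(F)(F)F
Why: O-sulfonylation of the kinetic methyl ketone enolate is the standard route to a 1-arylvinyl triflate.

Step 12
Reactants: 19 2-hydroxy-3-Lav-6-methoxy-4-(methoxymethoxy)benzaldehyde; 23 1-[2-(methoxymethoxy)phenyl]ethenyl trifluoromethanesulfonate
Product: 24 3-Lav-6-methoxy-4-(methoxymethoxy)-2-({1-[2-(methoxymethoxy)phenyl]ethenyl}oxy)benzaldehyde
Conditions: Pd2(dba)3 (2.5 mol%), t-BuXPhos (6 mol%), K3PO4, toluene, 80 °C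
Reagents that add atoms: none
Why: Palladium-catalysed C–O cross-coupling of a phenol with an enol triflate (aryl enol ether synthesis) should give the 1-arylvinyl ether; the vinyl–Pd species has no β-hydrogen and the weak base spares the aldehyde.

Step 13
Reactants: 24 3-Lav-6-methoxy-4-(methoxymethoxy)-2-({1-[2-(methoxymethoxy)phenyl]ethenyl}oxy)benzaldehyde
Product: 25 (2S)-8-Lav-5-methoxy-7-(methoxymethoxy)-2-[2-(methoxymethoxy)phenyl]-2,3-dihydro-4H-chromen-4-one
Conditions: [Rh(cod)Cl]2 (2.5 mol%), DTBM-SEGPHOS (5.5 mol%, enantiomer giving 2S), NaBArF4 (6 mol%), 1,4-dioxane, 60 °C, strictly anhydrous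
Reagents that add atoms: none
Why: Proposed new method: the formyl C–H of 24 should add oxidatively to the cationic Rh(I)–bisphosphine to give an acyl–Rh(III) hydride held by O1 and the enol-ether π bond, the 1,1-disubstituted O1–C2(Ar)=C3H2 alkene then inserts into Rh–H with H going to C2 and Rh to the terminal C3, and C–C reductive elimination from the seven-membered acyl–alkyl rhodacycle forms the C3–C4 bond. The closest known reaction type is the Rh(I)/chiral bisphosphine-catalysed enantioselective endo-hydroacylation of 1,1-disubstituted alkenes tethered to aryl aldehydes (2-substituted ortho-allylbenzaldehydes to 3-substituted tetralones, α-substituted 2-vinylbenzaldehydes to indanones, N-vinylindole-2-carbaldehydes), here transferred to an aryl 1-arylvinyl ether. Ring C (the pyran-4-one) is closed in the 6-endo-trig mode, both alkene carbons ending inside the new ring. The new C2 stereocentre is set in the hydride-insertion step by the chiral ligand, which selects the enol-ether face (catalyst control; the lavandulyl centre is too remote to matter, and a C2 epimer would be a separable diastereomer). The step needs endo over exo regioselectivity (flavanone, not the 2-aryl-2-methylbenzofuran-3-one), which the fully substituted C2 secures because exo closure would demand a tertiary α-oxybenzylic C–Rh and a reductive elimination that forms a quaternary centre, and it needs hydroacylation to outrun decarbonylation, which O1 chelation, the second ortho oxygen (5-OMe) and the wide-bite-angle ligand favour. The lavandulyl alkenes cannot reach the acyl–Rh centre from C8 and should stay untouched.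

Step 14
Reactants: 25 (2S)-8-Lav-5-methoxy-7-(methoxymethoxy)-2-[2-(methoxymethoxy)phenyl]-2,3-dihydro-4H-chromen-4-one
Product: 26 kushenol R
Conditions: ZnBr2 (2 equiv), n-PrSH (4 equiv), CH2Cl2, 0 °C, 10–15 min
Reagents that add atoms: none
Why: Lewis acid/thiol cleavage of both aryl MOM ethers under brief aprotic conditions should free the 7- and 2'-hydroxyls without protonating the lavandulyl alkenes or opening the flavanone, so C2 is not scrambled.

**Compound list**

1 | (S)-4-benzyloxazolidin-2-one | O=C1N[C@@H](Cc2ccccc2)CO1 | starting material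
2 | 3-methylbut-2-enoyl chloride | CC(C)=CC(=O)Cl | starting material
3 | lithium salt of (S)-4-benzyloxazolidin-2-one | O=C1N([Li])[C@@H](Cc2ccccc2)CO1 | intermediate
4 | (S)-4-benzyl-3-(3-methylbut-2-enoyl)oxazolidin-2-one | CC(C)=CC(=O)N1[C@@H](Cc2ccccc2)COC1=O | intermediate
5 | prenyl bromide (1-bromo-3-methylbut-2-ene) | CC(C)=CCBr | starting material
6 | sodium Z(O)-dienolate of 4 | C=C(C)/C=C(\[O-])N1[C@@H](Cc2ccccc2)COC1=O.[Na+] | intermediate
7 | (S)-4-benzyl-3-[(2S)-5-methyl-2-(prop-1-en-2-yl)hex-4-enoyl]oxazolidin-2-one | C=C(C)[C@H](CC=C(C)C)C(=O)N1[C@@H](Cc2ccccc2)COC1=O | intermediate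
8 | (S)-lavandulol, (2S)-5-methyl-2-(prop-1-en-2-yl)hex-4-en-1-ol | C=C(C)[C@H](CC=C(C)C)CO | intermediate
9 | (S)-lavandulyl iodide, (3S)-3-(iodomethyl)-2,6-dimethylhepta-1,5-diene | C=C(C)[C@H](CC=C(C)C)CI | intermediate
10 | 5-methoxyresorcinol | COc1cc(O)cc(O)c1 | starting material
11 | 1-methoxy-3,5-bis(methoxymethoxy)benzene | COCOc1cc(OC)cc(OCOC)c1 | intermediate
12 | 2-lithio-5-methoxy-1,3-bis(methoxymethoxy)benzene | COCOc1cc(OC)cc(OCOC)c1[Li] | intermediate
13 | 2-iodo-5-methoxy-1,3-bis(methoxymethoxy)benzene | COCOc1cc(OC)cc(OCOC)c1I | intermediate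
14 | lavandulyllithium (from 9) | C=C(C)[C@H](CC=C(C)C)C[Li] | intermediate
15 | lavandulylzinc chloride | C=C(C)[C@H](CC=C(C)C)C[Zn]Cl | intermediate
16 | 2-Lav-5-methoxy-1,3-bis(methoxymethoxy)benzene | C=C(C)[C@H](CC=C(C)C)Cc1c(OCOC)cc(OC)cc1OCOC | intermediate
17 | 4-lithio derivative of 16 (Li between OMOM and OMe) | C=C(C)[C@H](CC=C(C)C)Cc1c(OCOC)cc(OC)c([Li])c1OCOC | intermediate
18 | 3-Lav-6-methoxy-2,4-bis(methoxymethoxy)benzaldehyde | C=C(C)[C@H](CC=C(C)C)Cc1c(OCOC)cc(OC)c(C=O)c1OCOC | intermediate
19 | 2-hydroxy-3-Lav-6-methoxy-4-(methoxymethoxy)benzaldehyde | C=C(C)[C@H](CC=C(C)C)Cc1c(OCOC)cc(OC)c(C=O)c1O | intermediate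
20 | 2'-hydroxyacetophenone | CC(=O)c1ccccc1O | starting material
21 | 1-[2-(methoxymethoxy)phenyl]ethan-1-one | CC(=O)c1ccccc1OCOC | intermediate
22 | potassium enolate of 21 | C=C([O-])c1ccccc1OCOC.[K+] | intermediate
23 | 1-[2-(methoxymethoxy)phenyl]ethenyl trifluoromethanesulfonate | C=C(OS(=O)(=O)C(F)(F)F)c1ccccc1OCOC | intermediate
24 | 3-Lav-6-methoxy-4-(methoxymethoxy)-2-({1-[2-(methoxymethoxy)phenyl]ethenyl}oxy)benzaldehyde | C=C(C)[C@H](CC=C(C)C)Cc1c(OCOC)cc(OC)c(C=O)c1OC(=C)c1ccccc1OCOC | intermediate
25 | (2S)-8-Lav-5-methoxy-7-(methoxymethoxy)-2-[2-(methoxymethoxy)phenyl]-2,3-dihydro-4H-chromen-4-one | C=C(C)[C@H](CC=C(C)C)Cc1c(OCOC)cc(OC)c2c1O[C@H](c1ccccc1OCOC)CC2=O | intermediate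
26 | kushenol R, (2S)-7-hydroxy-2-(2-hydroxyphenyl)-5-methoxy-8-Lav-2,3-dihydro-4H-chromen-4-one | C=C(C)[C@H](CC=C(C)C)Cc1c(O)cc(OC)c2c1O[C@H](c1ccccc1O)CC2=O | target

**Step count and risks**

Total steps: 14. Longest linear sequence: 10 steps (1, 2, 3, 4, 7, 8, 9, 12, 13, 14).

Steps most likely to fail:

1. Step 13 (proposed new method). Possible failures: decarbonylation of the acyl–rhodium hydride before alkene insertion; insertion in the exo sense leading to five-ring closure; poor facial selectivity in the hydride insertion; Lewis-acid ionisation of the enol ether. Fallback with known chemistry, setting out from 16 and returning at 25: the in-flask aryllithium 17 is quenched with N-methoxy-N-methylacetamide to give the methyl ketone F1. Chelation-controlled MOM cleavage with MgBr2·OEt2 as in step 9 gives the 2-hydroxyacetophenone F2. Claisen–Schmidt condensation with 2-(methoxymethoxy)benzaldehyde (KOH, EtOH) gives the 2'-hydroxychalcone F3. Base-mediated oxa-Michael cyclisation (NaOAc, EtOH, reflux) should give 25 together with its C2 epimer F4. The two are diastereomers because of the fixed side-chain centre, so they would be separated by preparative HPLC and F4 re-equilibrated through F3 under the same conditions.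

2. Step 12. Possible failures: slow C–O reductive elimination from palladium because the phenoxide is flanked by two ortho substituents and can chelate through the formyl oxygen; base-induced loss of triflate from 23 to the arylalkyne. Fallback by carbonyl methylenation, setting out from 16 and returning at 24: aryllithium 17 is quenched with N-methoxy-N-methylcarbamoyl chloride to give the Weinreb amide F5. MgBr2·OEt2 removes the MOM group ortho to the amide to give the phenol F6. Acylation with 2-(methoxymethoxy)benzoic acid (EDC, DMAP) gives the aryl ester F7. Petasis methylenation (Cp2TiMe2, toluene, 65 °C) of the activated aryl ester, with the di-ortho-substituted Weinreb amide as the less reactive carbonyl, gives the enol ether F8. LiAlH4 (THF, −40 °C) then reduces the Weinreb amide to the aldehyde 24.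

3. Step 7. Possible failures: β-hydride elimination from the alkylpalladium intermediate (reduction of the aryl iodide, alkene isomerisation, erosion of the side-chain centre); slow transmetalation at the hindered di-ortho-alkoxy aryl–palladium. Fallback with reversed polarity, setting out from 11 and 9 and returning at 16: the aryllithium 12, generated as in step 6, is alkylated directly with iodide 9 (THF/DMPU, −78 → 0 °C, optionally 10 mol% CuBr·SMe2) in an SN2 reaction at the primary carbon. This makes the iodination of step 6 and the organozinc unnecessary and creates no new compound.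

Further compounds
F1 | step 13 | 1-[3-Lav-6-methoxy-2,4-bis(methoxymethoxy)phenyl]ethan-1-one | C=C(C)[C@H](CC=C(C)C)Cc1c(OCOC)cc(OC)c(C(C)=O)c1OCOC
F2 | step 13 | 1-[2-hydroxy-3-Lav-6-methoxy-4-(methoxymethoxy)phenyl]ethan-1-one | C=C(C)[C@H](CC=C(C)C)Cc1c(OCOC)cc(OC)c(C(C)=O)c1O
F3 | step 13 | (E)-1-[2-hydroxy-3-Lav-6-methoxy-4-(methoxymethoxy)phenyl]-3-[2-(methoxymethoxy)phenyl]prop-2-en-1-one | C=C(C)[C@H](CC=C(C)C)Cc1c(OCOC)cc(OC)c(C(=O)/C=C/c2ccccc2OCOC)c1O
F4 | step 13 | (2R)-epimer of 25 | C=C(C)[C@H](CC=C(C)C)Cc1c(OCOC)cc(OC)c2c1O[C@@H](c1ccccc1OCOC)CC2=O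
F5 | step 12 | N-methoxy-N-methyl-3-Lav-6-methoxy-2,4-bis(methoxymethoxy)benzamide | C=C(C)[C@H](CC=C(C)C)Cc1c(OCOC)cc(OC)c(C(=O)N(C)OC)c1OCOC
F6 | step 12 | 2-hydroxy-N-methoxy-N-methyl-3-Lav-6-methoxy-4-(methoxymethoxy)benzamide | C=C(C)[C@H](CC=C(C)C)Cc1c(OCOC)cc(OC)c(C(=O)N(C)OC)c1O
F7 | step 12 | 2-[methoxy(methyl)carbamoyl]-6-Lav-3-methoxy-5-(methoxymethoxy)phenyl 2-(methoxymethoxy)benzoate | C=C(C)[C@H](CC=C(C)C)Cc1c(OCOC)cc(OC)c(C(=O)N(C)OC)c1OC(=O)c1ccccc1OCOC
F8 | step 12 | N-methoxy-N-methyl-3-Lav-6-methoxy-4-(methoxymethoxy)-2-({1-[2-(methoxymethoxy)phenyl]ethenyl}oxy)benzamide | C=C(C)[C@H](CC=C(C)C)Cc1c(OCOC)cc(OC)c(C(=O)N(C)OC)c1OC(=C)c1ccccc1OCOC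
F0 | step 7 | none | none
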